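## Retrosynthetic overview

1. Target 21 ⇒ bis-PMB ether 20 ⇒ two twofold ester disconnections to one acyl donor, symmetric anhydride 17 (fragment 2): the last pair of esters comes from reductive acylation of quinone diester 18, the first pair from the two hydroxyls of quinone 10 (fragment 1).
2. Central ring B of 10 ⇒ acyclic 2,4,5-trioxohexanoate 9, closed by an intramolecular enolate–carbonyl condensation (Claisen/Dieckmann type, the ester-level member of the aldol family). 9 unfolds in one pot from dilactide 6, the head-to-tail dimer of arylpyruvic acid 5.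
3. 5 ⇒ Erlenmeyer azlactone 4 ⇒ PMB-protected 4-hydroxybenzaldehyde 2 + N-acetylglycine 3.
4. 17 ⇒ potassium (2Z,4S,5S)-4,5-epoxyhex-2-enoate 16 ⇒ Still–Gennari Z-olefination of epoxy aldehyde 13 ⇒ Sharpless epoxidation of (E)-crotyl alcohol 11, which sets every stereocentre.
5. Ring order: outer aryl rings A and C are bought; the oxiranes are made first (step 6); ring B is formed in step 5; no ring is made after the union.

Assumption: PMB = 4-methoxybenzyl, Ar = 4-[(4-methoxybenzyl)oxy]phenyl; all four acyl groups are read from the SMILES as (2Z)-3-[(2S,3S)-3-methyloxiran-2-yl]prop-2-enoyl, which is (2Z,4S,5S)-4,5-epoxyhex-2-enoyl.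

## Route

**Fragment 1 (terphenyl core)**

Step 1
Reactants: 1 4-hydroxybenzaldehyde
Product: 2 4-[(4-methoxybenzyl)oxy]benzaldehyde
Conditions: 4-methoxybenzyl chloride (1.1 equiv), K2CO3, DMF, 60 °C
Reagents that add atoms: 4-methoxybenzyl chloride, COc1ccc(CCl)cc1
Why: Williamson ether synthesis (phenoxide SN2 on a benzylic chloride) installs a phenol protecting group that survives hydroxide, methoxide and dithionite and can later be removed oxidatively.

Step 2
Reactants: 2 4-[(4-methoxybenzyl)oxy]benzaldehyde; 3 N-acetylglycine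
Product: 4 (4Z)-4-{4-[(4-methoxybenzyl)oxy]benzylidene}-2-methyl-1,3-oxazol-5(4H)-one
Conditions: Ac2O, NaOAc, 110 °C
Reagents that add atoms: none
Why: Erlenmeyer–Plöchl azlactone synthesis: Ac2O cyclodehydrates N-acetylglycine to the oxazolone, whose C4 enolate condenses with the aldehyde (Perkin-type) to give the thermodynamic Z-alkylidene azlactone.

Step 3
Reactants: 4 (4Z)-4-{4-[(4-methoxybenzyl)oxy]benzylidene}-2-methyl-1,3-oxazol-5(4H)-one
Product: 5 3-{4-[(4-methoxybenzyl)oxy]phenyl}-2-oxopropanoic acid (largely the Z-enol)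
Conditions: 3 M NaOH (aq), reflux, N2; then 2 M HCl, 0 °C
Reagents that add atoms: water, O
Why: Alkaline azlactone hydrolysis opens the ring to the α-acetamidocinnamate and then hydrolyses the enamide to the α-keto acid, with the benzylic ether inert to hydroxide and only briefly exposed to cold dilute acid.

Step 4
Reactants: 5 3-{4-[(4-methoxybenzyl)oxy]phenyl}-2-oxopropanoic acid (2 equiv)
Product: 6 (3Z,6Z)-3,6-bis{4-[(4-methoxybenzyl)oxy]benzylidene}-1,4-dioxane-2,5-dione
Conditions: DCC (1.1 equiv per acid), THF, 0 °C → rt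
Reagents that add atoms: none
Why: Steglich-type carbodiimide cyclodimerisation: each O-acylisourea acylates the enol hydroxyl of its partner head to tail, and the second acylation closes the six-membered dilactide with the Z geometry of the stable Z-enol.

Step 5
Reactants: 6 (3Z,6Z)-3,6-bis{4-[(4-methoxybenzyl)oxy]benzylidene}-1,4-dioxane-2,5-dione
Product: 10 2,5-dihydroxy-3,6-bis{4-[(4-methoxybenzyl)oxy]phenyl}cyclohexa-2,5-diene-1,4-dione, via ring-opened enol ester 7 (not isolated), via pyrandione 8 (not isolated), via trioxohexanoate 9 (not isolated)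
Conditions: NaOMe (3 equiv), THF/MeOH (10:1), 0 °C → rt; then 1 M HCl
Reagents that add atoms: none
Why: Methoxide opens one lactone to the ester enolate 7, C-acylation gives pyrandione 8, a second methanolysis gives 9, and its benzylic enolate closes ring B by an intramolecular Claisen (Dieckmann-type) condensation, the ester-level counterpart of an intramolecular aldol, after which tautomerisation to the dihydroxyquinone dianion makes the cascade irreversible; no stereocentre is involved.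

**Fragment 2 (epoxy enoyl donor)**

Step 6
Reactants: 11 (2E)-but-2-en-1-ol
Product: 12 [(2S,3S)-3-methyloxiran-2-yl]methanol
Conditions: Ti(OiPr)4 (5 mol %), L-(+)-diisopropyl tartrate (6 mol %), t-BuOOH (isooctane), 4 Å MS, CH2Cl2, −20 °C; non-aqueous work-up, distillation
Reagents that add atoms: tert-butyl hydroperoxide, CC(C)(C)OO
Why: Sharpless asymmetric epoxidation: the L-(+)-tartrate titanium complex delivers oxygen to the face of the E-allylic alcohol that gives the (2S,3S)-epoxide, and the trans relationship follows stereospecifically from the E alkene.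

Step 7
Reactants: 12 [(2S,3S)-3-methyloxiran-2-yl]methanol
Product: 13 (2R,3S)-3-methyloxirane-2-carbaldehyde
Conditions: nPr4N[RuO4] (5 mol %), N-methylmorpholine N-oxide, 4 Å MS, CH2Cl2, 0 °C → rt; silica plug, cold concentration, used at once
Reagents that add atoms: none
Why: Ley–Griffith oxidation under neutral, non-aqueous conditions gives the volatile epoxy aldehyde without epimerising the oxirane carbon (the descriptor changes to 2R only through the priority change).

Step 8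
Reactants: 13 (2R,3S)-3-methyloxirane-2-carbaldehyde; 14 methyl [bis(2,2,2-trifluoroethoxy)phosphoryl]acetate
Product: 15 methyl (2Z)-3-[(2S,3S)-3-methyloxiran-2-yl]prop-2-enoate
Conditions: KN(SiMe3)2, 18-crown-6, THF, −78 °C
Reagents that add atoms: none
Why: Still–Gennari variant of the Horner–Wadsworth–Emmons olefination: the trifluoroethyl phosphonate with a dissociated potassium counter-ion eliminates under kinetic control to the Z-enoate, leaving both oxirane stereocentres untouched.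

Step 9
Reactants: 15 methyl (2Z)-3-[(2S,3S)-3-methyloxiran-2-yl]prop-2-enoate
Product: 16 potassium (2Z)-3-[(2S,3S)-3-methyloxiran-2-yl]prop-2-enoate
Conditions: KOSiMe3 (1.05 equiv), Et2O, 0 °C → rt; filter the precipitated salt
Reagents that add atoms: potassium trimethylsilanolate, C[Si](C)(C)[O-].[K+]
Why: Anhydrous silanolate ester cleavage (Laganis–Chenard) gives the carboxylate salt directly, so the free Z-epoxy acid, which lactonises by acid-promoted epoxide opening, is never generated.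

Step 10
Reactants: 16 potassium (2Z)-3-[(2S,3S)-3-methyloxiran-2-yl]prop-2-enoate (2 equiv)
Product: 17 (2Z)-3-[(2S,3S)-3-methyloxiran-2-yl]prop-2-enoic anhydride
Conditions: (COCl)2 (0.5 equiv), CH2Cl2, 0 °C → rt, Ar; filter KCl, concentrate cold, keep as a titrated CH2Cl2 solution
Reagents that add atoms: none
Why: Symmetric anhydride formation from a carboxylate salt: oxalyl chloride turns half of the salt into the acyl chloride with loss of CO and CO2, the other half acylates it on oxygen, and because no proton source is present the oxiranes, their stereocentres and the Z alkenes are untouched.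

**Union and end game**

Step 11
Reactants: 10 2,5-dihydroxy-3,6-bis{4-[(4-methoxybenzyl)oxy]phenyl}cyclohexa-2,5-diene-1,4-dione; 17 (2Z)-3-[(2S,3S)-3-methyloxiran-2-yl]prop-2-enoic anhydride (3 equiv)
Product: 18 2,5-bis{4-[(4-methoxybenzyl)oxy]phenyl}-3,6-dioxocyclohexa-1,4-diene-1,4-diyl bis{(2Z)-3-[(2S,3S)-3-methyloxiran-2-yl]prop-2-enoate}
Conditions: Et3N (2.2 equiv), DMAP (5 mol %), CH2Cl2, −20 → 0 °C, Ar; cold pH 7 buffer wash, crystallisation
Reagents that add atoms: none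
Why: O-acylation with an anhydride (nucleophilic acyl substitution, DMAP acyl transfer): the two enolic hydroxyls of the quinone are the only free OH groups, each vinylogous carboxylate takes one acyl group as in the classical diacetates of such quinones, and excess anhydride drives the acyl-transfer equilibrium under basic, acid-free conditions.

Step 12
Reactants: 18 2,5-bis{4-[(4-methoxybenzyl)oxy]phenyl}-3,6-dioxocyclohexa-1,4-diene-1,4-diyl bis{(2Z)-3-[(2S,3S)-3-methyloxiran-2-yl]prop-2-enoate}; 17 (2Z)-3-[(2S,3S)-3-methyloxiran-2-yl]prop-2-enoic anhydride (3 equiv)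
Product: 20 3,6-bis{4-[(4-methoxybenzyl)oxy]phenyl}benzene-1,2,4,5-tetrayl tetrakis{(2Z)-3-[(2S,3S)-3-methyloxiran-2-yl]prop-2-enoate}, via hydroquinone diester 19 (not isolated)
Conditions: (a) Na2S2O4, EtOAc/pH 7 buffer, rt, Ar, 10 min; organic layer dried over Na2SO4; (b) 17, Et3N, DMAP (0.2 equiv), CH2Cl2, 0 °C → rt
Reagents that add atoms: none
Why: Reductive acylation: dithionite reduces the quinone to hydroquinone diester 19, which is much less air-sensitive than a free tetraol, and DMAP-catalysed esterification of its two new phenols with 17 completes the fourfold ester without acid, so no stereocentre or Z alkene is touched.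

Step 13
Reactants: 20 3,6-bis{4-[(4-methoxybenzyl)oxy]phenyl}benzene-1,2,4,5-tetrayl tetrakis{(2Z)-3-[(2S,3S)-3-methyloxiran-2-yl]prop-2-enoate}
Product: 21 3,6-bis(4-hydroxyphenyl)benzene-1,2,4,5-tetrayl tetrakis{(2Z)-3-[(2S,3S)-3-methyloxiran-2-yl]prop-2-enoate} (CNP0249571.1)
Conditions: DDQ (3 equiv), CH2Cl2/pH 7 phosphate buffer (10:1), 0 °C → rt
Reagents that add atoms: none
Why: Oxidative PMB ether cleavage: DDQ oxidises the electron-rich 4-methoxybenzyl groups to oxocarbenium ions that water hydrolyses, under buffered neutral conditions that leave aryl esters, Z-enoates and oxiranes intact.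

## Compound list

1 | 4-hydroxybenzaldehyde | O=Cc1ccc(O)cc1 | starting material
2 | 4-[(4-methoxybenzyl)oxy]benzaldehyde | COc1ccc(COc2ccc(C=O)cc2)cc1 | intermediate
3 | N-acetylglycine | CC(=O)NCC(=O)O | starting material
4 | (4Z)-4-{4-[(4-methoxybenzyl)oxy]benzylidene}-2-methyl-1,3-oxazol-5(4H)-one | CC1=N/C(=C\c2ccc(OCc3ccc(OC)cc3)cc2)C(=O)O1 | intermediate
5 | 3-{4-[(4-methoxybenzyl)oxy]phenyl}-2-oxopropanoic acid (keto form drawn; largely Z-enol) | COc1ccc(COc2ccc(CC(=O)C(=O)O)cc2)cc1 | intermediate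
6 | (3Z,6Z)-3,6-bis{4-[(4-methoxybenzyl)oxy]benzylidene}-1,4-dioxane-2,5-dione | O=C1O/C(=C\c2ccc(OCc3ccc(OC)cc3)cc2)C(=O)O/C1=C\c1ccc(OCc2ccc(OC)cc2)cc1 | intermediate
7 | methyl (2Z)-3-Ar-2-[(3-Ar-2-oxopropanoyl)oxy]prop-2-enoate, formed as its enolate (not isolated) | COC(=O)/C(=C/c1ccc(OCc2ccc(OC)cc2)cc1)OC(=O)C(=O)Cc1ccc(OCc2ccc(OC)cc2)cc1 | intermediate
8 | (6Z)-3-hydroxy-4-Ar-6-(Ar-methylidene)-2H-pyran-2,5(6H)-dione (not isolated) | O=C1O/C(=C\c2ccc(OCc3ccc(OC)cc3)cc2)C(=O)C(c2ccc(OCc3ccc(OC)cc3)cc2)=C1O | intermediate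
9 | methyl 3,6-bis(Ar)-2,4,5-trioxohexanoate, formed as its enolates (not isolated) | COC(=O)C(=O)C(c1ccc(OCc2ccc(OC)cc2)cc1)C(=O)C(=O)Cc1ccc(OCc2ccc(OC)cc2)cc1 | intermediate
10 | 2,5-dihydroxy-3,6-bis{4-[(4-methoxybenzyl)oxy]phenyl}cyclohexa-2,5-diene-1,4-dione | O=C1C(O)=C(c2ccc(OCc3ccc(OC)cc3)cc2)C(=O)C(O)=C1c1ccc(OCc2ccc(OC)cc2)cc1 | intermediate
11 | (2E)-but-2-en-1-ol | C/C=C/CO | starting material
12 | [(2S,3S)-3-methyloxiran-2-yl]methanol | C[C@@H]1O[C@H]1CO | intermediate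
13 | (2R,3S)-3-methyloxirane-2-carbaldehyde | C[C@@H]1O[C@H]1C=O | intermediate
14 | methyl [bis(2,2,2-trifluoroethoxy)phosphoryl]acetate | COC(=O)CP(=O)(OCC(F)(F)F)OCC(F)(F)F | starting material
15 | methyl (2Z)-3-[(2S,3S)-3-methyloxiran-2-yl]prop-2-enoate | C[C@@H]1O[C@H]1/C=C\C(=O)OC | intermediate
16 | potassium (2Z)-3-[(2S,3S)-3-methyloxiran-2-yl]prop-2-enoate | C[C@@H]1O[C@H]1/C=C\C(=O)[O-].[K+] | intermediate
17 | (2Z)-3-[(2S,3S)-3-methyloxiran-2-yl]prop-2-enoic anhydride | C[C@@H]1O[C@H]1/C=C\C(=O)OC(=O)/C=C\[C@@H]1O[C@H]1C | intermediate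
18 | 2,5-bis{4-[(4-methoxybenzyl)oxy]phenyl}-3,6-dioxocyclohexa-1,4-diene-1,4-diyl bis{(2Z)-3-[(2S,3S)-3-methyloxiran-2-yl]prop-2-enoate} | O=C1C(OC(=O)/C=C\[C@@H]2O[C@H]2C)=C(c2ccc(OCc3ccc(OC)cc3)cc2)C(=O)C(OC(=O)/C=C\[C@@H]2O[C@H]2C)=C1c1ccc(OCc2ccc(OC)cc2)cc1 | intermediate
19 | 2,5-dihydroxy-3,6-bis{4-[(4-methoxybenzyl)oxy]phenyl}benzene-1,4-diyl bis{(2Z)-3-[(2S,3S)-3-methyloxiran-2-yl]prop-2-enoate} (not isolated) | Oc1c(OC(=O)/C=C\[C@@H]2O[C@H]2C)c(-c2ccc(OCc3ccc(OC)cc3)cc2)c(O)c(OC(=O)/C=C\[C@@H]2O[C@H]2C)c1-c1ccc(OCc2ccc(OC)cc2)cc1 | intermediate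
20 | 3,6-bis{4-[(4-methoxybenzyl)oxy]phenyl}benzene-1,2,4,5-tetrayl tetrakis{(2Z)-3-[(2S,3S)-3-methyloxiran-2-yl]prop-2-enoate} | C[C@@H]1O[C@H]1/C=C\C(=O)Oc1c(OC(=O)/C=C\[C@@H]2O[C@H]2C)c(-c2ccc(OCc3ccc(OC)cc3)cc2)c(OC(=O)/C=C\[C@@H]2O[C@H]2C)c(OC(=O)/C=C\[C@@H]2O[C@H]2C)c1-c1ccc(OCc2ccc(OC)cc2)cc1 | intermediate
21 | 3,6-bis(4-hydroxyphenyl)benzene-1,2,4,5-tetrayl tetrakis{(2Z)-3-[(2S,3S)-3-methyloxiran-2-yl]prop-2-enoate} | C[C@@H]1O[C@H]1/C=C\C(=O)Oc1c(OC(=O)/C=C\[C@@H]2O[C@H]2C)c(-c2ccc(O)cc2)c(OC(=O)/C=C\[C@@H]2O[C@H]2C)c(OC(=O)/C=C\[C@@H]2O[C@H]2C)c1-c1ccc(O)cc1 | target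

## Step count and risks

Total step count: 13. Longest linear sequence: 8 steps (1, 2, 3, 4, 5, 11, 12, 13). The fragment 2 branch (steps 6–10) is equally long through steps 11–13 and joins at step 11.

**Step 5 (cascade to ring B).** Simple methanolysis of the enol-ester links in 6 or 7 to two molecules of methyl arylpyruvate can outrun C-acylation. The carbodiimide dimerisation of step 4 that feeds it is also uncertain. The fallback sets out from 2 and comes back at 10, entering through 9. Aldehyde 2 is reduced (NaBH4, MeOH, 0 °C) to {4-[(4-methoxybenzyl)oxy]phenyl}methanol F1. Neutral Appel chlorination (PPh3, CCl4, CH2Cl2) gives 1-(chloromethyl)-4-[(4-methoxybenzyl)oxy]benzene F2. Magnesium insertion (Mg turnings, 2-MeTHF, slow addition, 0 °C, to limit Wurtz coupling) gives {4-[(4-methoxybenzyl)oxy]benzyl}magnesium chloride F3. Addition of F3 (2.2 equiv) to N,N'-dimethoxy-N,N'-dimethyloxamide gives 1,4-bis{4-[(4-methoxybenzyl)oxy]phenyl}butane-2,3-dione F4. F4 with dimethyl oxalate and NaOMe (THF/MeOH) is C-acylated intermolecularly to 9, which closes ring B by the same intramolecular Claisen condensation to 10. This reaches the cyclisation substrate without any enol-ester link.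

**Step 11 (acylation of the quinone hydroxyls).** The acyl transfer to a vinylogous carboxylate is an equilibrium. Product 18 is a vinylogous anhydride that hydrolyses easily, and DMAP can isomerise the Z-enoyl unit by conjugate addition and elimination. Any minor-enantiomer acid from step 6 also ends up in diastereomeric esters that must be removed at 20. The fallback sets out from 10 (with aldehyde 13) and comes back at 20, so that steps 10 to 12 are bypassed. Quinone 10 is reduced (Na2S2O4, EtOAc/H2O, Ar) to 3,6-bis{4-[(4-methoxybenzyl)oxy]phenyl}benzene-1,2,4,5-tetraol F5. All four hydroxyls of F5 are esterified with the robust, commercially available [bis(2,2,2-trifluoroethoxy)phosphoryl]acetic acid (DCC, DMAP cat., CH2Cl2) to 3,6-bis{4-[(4-methoxybenzyl)oxy]phenyl}benzene-1,2,4,5-tetrayl tetrakis{[bis(2,2,2-trifluoroethoxy)phosphoryl]acetate} F6. A fourfold Still–Gennari olefination of F6 with aldehyde 13 (KN(SiMe3)2, 18-crown-6, THF, −78 °C) then builds the Z-enoates directly on the core to give 20. No epoxy-enoyl electrophile and no quinone enol ester is needed.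

**Step 13 (DDQ deprotection).** Aryl PMB ethers are cleaved by DDQ more slowly than alkyl ones, and long exposure endangers the vinyl oxiranes and the liberated phenols. The fallback sets out from 10 and comes back at 21, replacing the oxidatively removed group by a fluoride-labile one. The PMB groups are removed on the robust quinone (TFA, anisole, CH2Cl2, 0 °C) to give 2,5-dihydroxy-3,6-bis(4-hydroxyphenyl)cyclohexa-2,5-diene-1,4-dione (atromentin) F7. TBSCl (2.2 equiv) and imidazole in DMF silylate the two phenols (any silyl ester at the vinylogous-acid hydroxyls is lost on aqueous work-up) to give 2,5-dihydroxy-3,6-bis{4-[(tert-butyldimethylsilyl)oxy]phenyl}cyclohexa-2,5-diene-1,4-dione F8. Acylation with 17 as in step 11 gives 2,5-bis{4-[(tert-butyldimethylsilyl)oxy]phenyl}-3,6-dioxocyclohexa-1,4-diene-1,4-diyl bis{(2Z)-3-[(2S,3S)-3-methyloxiran-2-yl]prop-2-enoate} F9. Na2S2O4 reduction as in step 12 gives 2,5-dihydroxy-3,6-bis{4-[(tert-butyldimethylsilyl)oxy]phenyl}benzene-1,4-diyl bis{(2Z)-3-[(2S,3S)-3-methyloxiran-2-yl]prop-2-enoate} F10, which is not isolated. Its acylation with 17 gives 3,6-bis{4-[(tert-butyldimethylsilyl)oxy]phenyl}benzene-1,2,4,5-tetrayl tetrakis{(2Z)-3-[(2S,3S)-3-methyloxiran-2-yl]prop-2-enoate} F11. Buffered fluoride (Bu4NF/AcOH 1:1, THF, 0 °C) then releases 21.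

## Further compounds

F1 | step 5 | {4-[(4-methoxybenzyl)oxy]phenyl}methanol | COc1ccc(COc2ccc(CO)cc2)cc1
F2 | step 5 | 1-(chloromethyl)-4-[(4-methoxybenzyl)oxy]benzene | COc1ccc(COc2ccc(CCl)cc2)cc1
F3 | step 5 | {4-[(4-methoxybenzyl)oxy]benzyl}magnesium chloride | COc1ccc(COc2ccc(C[Mg]Cl)cc2)cc1
F4 | step 5 | 1,4-bis{4-[(4-methoxybenzyl)oxy]phenyl}butane-2,3-dione | COc1ccc(COc2ccc(CC(=O)C(=O)Cc3ccc(OCc4ccc(OC)cc4)cc3)cc2)cc1
F5 | step 11 | 3,6-bis{4-[(4-methoxybenzyl)oxy]phenyl}benzene-1,2,4,5-tetraol | Oc1c(O)c(-c2ccc(OCc3ccc(OC)cc3)cc2)c(O)c(O)c1-c1ccc(OCc2ccc(OC)cc2)cc1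
F6 | step 11 | 3,6-bis{4-[(4-methoxybenzyl)oxy]phenyl}benzene-1,2,4,5-tetrayl tetrakis{[bis(2,2,2-trifluoroethoxy)phosphoryl]acetate} | O=C(CP(=O)(OCC(F)(F)F)OCC(F)(F)F)Oc1c(OC(=O)CP(=O)(OCC(F)(F)F)OCC(F)(F)F)c(-c2ccc(OCc3ccc(OC)cc3)cc2)c(OC(=O)CP(=O)(OCC(F)(F)F)OCC(F)(F)F)c(OC(=O)CP(=O)(OCC(F)(F)F)OCC(F)(F)F)c1-c1ccc(OCc2ccc(OC)cc2)cc1
F7 | step 13 | 2,5-dihydroxy-3,6-bis(4-hydroxyphenyl)cyclohexa-2,5-diene-1,4-dione (atromentin) | O=C1C(O)=C(c2ccc(O)cc2)C(=O)C(O)=C1c1ccc(O)cc1
F8 | step 13 | 2,5-dihydroxy-3,6-bis{4-[(tert-butyldimethylsilyl)oxy]phenyl}cyclohexa-2,5-diene-1,4-dione | CC(C)(C)[Si](C)(C)Oc1ccc(cc1)C1=C(O)C(=O)C(c2ccc(O[Si](C)(C)C(C)(C)C)cc2)=C(O)C1=O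
F9 | step 13 | 2,5-bis{4-[(tert-butyldimethylsilyl)oxy]phenyl}-3,6-dioxocyclohexa-1,4-diene-1,4-diyl bis{(2Z)-3-[(2S,3S)-3-methyloxiran-2-yl]prop-2-enoate} | O=C1C(OC(=O)/C=C\[C@@H]2O[C@H]2C)=C(c2ccc(O[Si](C)(C)C(C)(C)C)cc2)C(=O)C(OC(=O)/C=C\[C@@H]2O[C@H]2C)=C1c1ccc(O[Si](C)(C)C(C)(C)C)cc1
F10 | step 13 | 2,5-dihydroxy-3,6-bis{4-[(tert-butyldimethylsilyl)oxy]phenyl}benzene-1,4-diyl bis{(2Z)-3-[(2S,3S)-3-methyloxiran-2-yl]prop-2-enoate} | Oc1c(OC(=O)/C=C\[C@@H]2O[C@H]2C)c(-c2ccc(O[Si](C)(C)C(C)(C)C)cc2)c(O)c(OC(=O)/C=C\[C@@H]2O[C@H]2C)c1-c1ccc(O[Si](C)(C)C(C)(C)C)cc1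
F11 | step 13 | 3,6-bis{4-[(tert-butyldimethylsilyl)oxy]phenyl}benzene-1,2,4,5-tetrayl tetrakis{(2Z)-3-[(2S,3S)-3-methyloxiran-2-yl]prop-2-enoate} | C[C@@H]1O[C@H]1/C=C\C(=O)Oc1c(OC(=O)/C=C\[C@@H]2O[C@H]2C)c(-c2ccc(O[Si](C)(C)C(C)(C)C)cc2)c(OC(=O)/C=C\[C@@H]2O[C@H]2C)c(OC(=O)/C=C\[C@@H]2O[C@H]2C)c1-c1ccc(O[Si](C)(C)C(C)(C)C)cc1
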